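All constants were chosen freely; the flask was simulated.

The stirred vessel runs the same chemistry by different orders of addition, and each recipe ends with its own amount of side product.

| setting | grey | amber | teal | ochre |
|---|---|---|---|---|
| starting material | 10 mM | 10 mM | 10 mM | 10 mM |
| partner | 2.50 equiv (in portions, 3, over 1.5 min) | 2.50 equiv | 2.50 equiv | 2.50 equiv (fed, over 1.5 min) |
| second reagent | 1.10 equiv | 1.10 equiv (fed, over 1.5 min) | 1.10 equiv | 1.10 equiv |
| third reagent | 4.00 equiv | 4.00 equiv | 4.00 equiv | 4.00 equiv |
| time | 4.0 min | 4.0 min | 4.0 min | 4.0 min |
| remark | first portion at the start, last at 1.5 min | all else is in the flask from the start; the feed brings no volume worth counting | everything together at the start | all else is in the flask from the start; the feed brings no volume worth counting |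

    third reagent + intermediate B → target (k1 = 9.57 /M/s)
    second reagent + intermediate A → intermediate B (k2 = 54.4 /M/s)
    starting material + second reagent → side product (k3 = 2.41 /M/s)
    starting material + partner → intermediate A (k4 = 1.74 /M/s)
    second reagent ⇌ dormant form (K5 = 0.349, k5 = 0.223 /s)

- which flask leads in amount of side product, in percent of the starting material charged ("all alike" within 1.5 percentage points) (grey / amber / teal / ochre / all alike)
- how much side product is there at the end, in percent of the starting material charged: grey
- how much side product is there at the end, in percent of the starting material charged: amber
- how much side product is there at the end, in percent of the starting material charged: teal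
- how much side product is there at the end, in percent of the starting material charged: ochre

Follow one molecule of starting material in teal. It leaves either with partner, towards intermediate A, or with free second reagent, into side product. In teal, intermediate A has a half-life of 1.2 s by second reagent at charge, shorter than the 0.27 min of starting material by partner, so each starting material consumed in teal costs about one equivalent of second reagent by either exit. At equilibrium the dormant form leaves 74.1% of the second reagent free. Take d as free second reagent and b as partner, both in fractions of the starting charge.

The side exit's rate over the sum of both exit rates, at teal's opening charges, is 31.1%; this is the fork chance, a selectivity. Drawn against the fraction consumed, teal's side-product curve rises at that slope. Halfway through teal, d is 0.445 and b about 2.16, so the slope is 22.2%. At teal's far end, d is 0.0741 and b about 1.72, so the curve flattens to 5.63%. The last starting material in teal then has a half-life by partner near 0.386 min, which fits about 10.4 times into the run. Teal's level is the mean of these slopes, weighted to the middle, 20.9% by this reckoning. Grey, with its first portion of partner, opens at 57.5%, higher than teal's opening. Ochre opens with no partner, so its first molecules face no other exit, and amber opens with no second reagent. From these openings the reckoned order is ochre, grey, teal, amber.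

The forecast names ochre: 41% for grey, 3.5% for amber, 21.5% for teal and 47% for ochre, on the grounds that “Feeding second reagent starves the side path”. Its teal figure stands above the 20.9% reckoned here.

The simulation gives ochre the lead, with grey 41.6%, amber 3.97%, teal 23.0% and ochre 48.1%, each inside the forecast's range. In amber at 0.284 min, the partner exit used starting material 25 times as fast as the side exit, and 15 times as fast at 4.00 min. Amber's fork chance thus reads 3.90% and then 6.35% at those two moments.

A neighbour of amber is fed 1.90 equiv of second reagent over the same time. One equivalent is in by 0.789 min, when about 12.7% of the starting material would stand if it kept teal's half-life by partner at charge. With the whole excess of second reagent in, which the feed reaches only at its end, and one equivalent of partner spent, the fork chance is 38.1%. As a rough estimate this puts 4.84% on top of amber's level, or 8.81%. The neighbour gives 9.65%.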